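**Retrosynthetic overview**
1. Target ⇐ 6,9,11-triol (bis-acetylation) ⇐ ten-membered 2-methylene ketone (reagent-controlled reduction at C6).
2. Key disconnection C3–C4: the ten-membered ring is closed last by coupling the homoenolate of the C6 ketone (C4 made nucleophilic by opening a 1-alkenylcyclopropanol) with a (Z)-alkenyl iodide at C3.
3. The (Z)-iodoalkene comes from a cis-fused lactol by Stork–Zhao olefination; the C8–C9 bond comes from an allylsilane and the lactol carbon C9.
4. The cis-fused lactol comes from Baeyer–Villiger oxidation of the [2+2] adduct of methoxyketene and (R)-α-phellandrene (sets C1 and C10; C14 from the chiral pool); the C11 carbinol comes from hydrogen-atom-transfer hydration.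
5. Ring order: cyclohexane (bought) → cyclobutanone → γ-lactone (temporary) → ten-membered carbocycle.

Assumption: locants C1–C20 are the eunicellane locants of the target (ring fusion C1/C10, C19 = methylene carbon on C7); 8 and 9 are bought; the hemiacetal carbon of 6, 7 and 15 is an inconsequential epimer mixture and is drawn without a descriptor.

**Step 1**
Reactants: 1 (R)-(−)-α-phellandrene; 2 methoxyacetyl chloride
Product: 4 cis-fused cyclobutanone 8-methoxy-2-methyl-5-(propan-2-yl)bicyclo[4.2.0]oct-2-en-7-one (four-membered ring anti to the isopropyl group; C=O carbon = future C2 on C1; CH(OMe) = future C9 on C10; OMe endo), via methoxyketene 3 (not isolated)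
Conditions: Et3N, hexane, reflux, slow addition of 2
Reagents that add atoms: none
Why: Ketene–alkene [2+2] cycloaddition: methoxyketene adds suprafacially to the less substituted C1=C10 double bond on the face opposite the C14 isopropyl group, with the carbonyl carbon bonding to the diene terminus C1 and the methoxy carbon to C10, so C1 and C10 are set cis to each other and trans to the isopropyl group.

**Step 2**
Reactants: 4 cyclobutanone
Product: 6 cis-fused lactol (pseudo-acid) 3-hydroxy-4-methyl-7-(propan-2-yl)-3a,6,7,7a-tetrahydro-2-benzofuran-1(3H)-one, via methoxy lactone 5 (not isolated)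
Conditions: 30% aq. H2O2, AcOH, 0 °C; then 1 M HCl, THF, 23 °C
Reagents that add atoms: hydrogen peroxide (OO); water (O)
Why: Baeyer–Villiger oxidation: the strained cyclobutanone takes up H2O2 faster than the trisubstituted alkene is epoxidised, the oxygen-bearing C9 migrates with retention in preference to C1, and hydrolysis of the acylal gives the lactol with C1 and C10 still locked cis in the five-membered ring.

**Step 3**
Reactants: 6 lactol
Product: 7 dihydroxy lactone 3,4-dihydroxy-4-methyl-7-(propan-2-yl)hexahydro-2-benzofuran-1(3H)-one (C11 OH trans to the C10–C9 bond)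
Conditions: Co(acac)2 (20 mol%), PhSiH3 (2.5 equiv), O2 (1 atm), i-PrOH, 23 °C
Reagents that add atoms: dioxygen (O=O)
Why: Mukaiyama hydration (hydrogen-atom transfer): Markovnikov H-atom transfer to C12 gives the tertiary C11 radical, which is trapped by O2 on the convex face, axially and anti to the axial C10–C9 bond, so the new hydroxyl is trans to C9 (11R).

**Step 4**
Reactants: 8 (2-bromoallyl)trimethylsilane; 9 1-ethoxycyclopropan-1-ol
Product: 13 1-[3-(trimethylsilyl)prop-1-en-2-yl]cyclopropyl acetate, via Grignard reagent 10 (not isolated), via cyclopropanone 11 (not isolated), via magnesium cyclopropanolate 12 (not isolated)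
Conditions: 8, Mg, THF, reflux; 9, MeMgBr, THF, 0 °C; combine, reflux; then Ac2O, DMAP (cat.), 0 → 23 °C
Reagents that add atoms: acetic anhydride (CC(=O)OC(C)=O)
Why: Grignard addition to cyclopropanone released from the magnesium salt of its hemiacetal gives the 1-alkenylcyclopropanol (a masked ketone homoenolate), and acetylating the alkoxide in the same flask blocks the semipinacol ring expansion that the free cyclopropanol would suffer under Lewis acid; no stereocentre is formed.

**Step 5**
Reactants: 7 dihydroxy lactone; 13 allylsilane acetate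
Product: 14 lactone 3-{2-[1-(acetyloxy)cyclopropyl]prop-2-en-1-yl}-4-hydroxy-4-methyl-7-(propan-2-yl)hexahydro-2-benzofuran-1(3H)-one (9R)
Conditions: BF3·OEt2 (2 equiv), CH2Cl2, −78 → −40 °C; then 1 M HCl, THF, 23 °C
Reagents that add atoms: none
Why: Hosomi–Sakurai allylation: BF3 ionises the lactol to the cyclic acyloxocarbenium ion (or its open aldehyde complex), the allylsilane attacks C9 on the convex face of the cis-fused bicycle anti to the C10–C11 bond (also the Felkin–Anh sense for the open form) to give 9R, and the hydroxy acid relactonises.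

**Step 6**
Reactants: 14 lactone
Product: 15 lactol 3-[2-(1-hydroxycyclopropyl)prop-2-en-1-yl]-4-methyl-7-(propan-2-yl)octahydro-2-benzofuran-1,4-diol
Conditions: i-Bu2AlH (5 equiv), CH2Cl2, −78 °C; aq. potassium sodium tartrate
Reagents that add atoms: none
Why: Hydride reduction with i-Bu2AlH at −78 °C stops at the aluminium lactolate, so the γ-lactone becomes the lactol (masked C2 aldehyde), and the excess reagent removes the cyclopropyl acetate; no stereocentre is touched.

**Step 7**
Reactants: 15 lactol
Product: 17 (Z)-iodoalkene triol (C1 bears (Z)-CH=C(I)CH3; C10 bears CH(OH)CH2C(=CH2)-(1-hydroxycyclopropyl); C11 OH), via hydroxy aldehyde 16 (not isolated)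
Conditions: [Ph3PEt]I, n-BuLi, THF, 23 °C; I2, −78 °C; NaN(SiMe3)2, −78 → −20 °C; then 15 (pre-treated with NaN(SiMe3)2, 3 equiv), −78 → −20 °C
Reagents that add atoms: ethyltriphenylphosphonium iodide (CC[P+](c1ccccc1)(c1ccccc1)c1ccccc1.[I-]); iodine (II)
Why: Stork–Zhao–Wittig olefination: the α-iodo ylide reacts with the aldehyde tautomer through the kinetically favoured cis-oxaphosphetane to give the (Z)-2-iodoalkene with iodine cis to C1, which fixes the later 2Z geometry, and opening the lactol frees the C9 hydroxyl.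

**Step 8**
Reactants: 17 (Z)-iodoalkene triol
Product: 18 macrocyclic enone (1S,2Z,9R,10S,11R,14R)-9,11-dihydroxyeunicella-2,7(19)-dien-6-one
Conditions: Pd(OAc)2 (10 mol%), XPhos (20 mol%), Cs2CO3 (2.5 equiv), toluene, 80 °C, slow addition of 17 (final 2 mM)
Reagents that add atoms: none
Why: Proposed new method: oxidative addition of the alkenyl iodide to zerovalent palladium (retention of Z), iodide-for-cyclopropoxide exchange and strain-driven β-carbon elimination give the palladium homoenolate of the C6 ketone, in which C4 (β to the carbonyl, normally electrophilic) is nucleophilic, and reductive elimination with the formerly electrophilic C3 closes the ten-membered ring without creating a stereocentre; the closest known reactions are intermolecular palladium-catalysed ring-opening cross-couplings of cyclopropanols (ketone homoenolates) with aryl and alkenyl halides, and the bulky biaryl phosphine is chosen to outpace β-hydride elimination.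

**Step 9**
Reactants: 18 macrocyclic enone
Product: 19 triol (1S,2Z,6R,9R,10S,11R,14R)-eunicella-2,7(19)-diene-6,9,11-triol
Conditions: (S)-2-methyl-CBS-oxazaborolidine (1 equiv), catecholborane (4 equiv), toluene, −78 °C; MeOH, then aq. NaHCO3
Reagents that add atoms: none
Why: Corey–Bakshi–Shibata reduction: with the α-methylene carbon C7 as the large group and the C5 methylene as the small one, the (S)-oxazaborolidine delivers hydride to give the 6R allylic alcohol under reagent control, and catecholborane at −78 °C leaves the alkenes alone.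

**Step 10**
Reactants: 19 triol
Product: 20 target (1S,2Z,6R,9R,10S,11R,14R)-eunicella-2,7(19)-diene-6,9,11-triol 6,9-diacetate
Conditions: Ac2O (3 equiv), pyridine, DMAP (5 mol%), CH2Cl2, 0 °C
Reagents that add atoms: acetic anhydride (CC(=O)OC(C)=O)
Why: DMAP-catalysed acylation: the two secondary alcohols at C6 and C9 are acetylated while the hindered tertiary C11 alcohol does not react at 0 °C, so no stereocentre is touched.

**Compound list**
1 | (R)-(−)-α-phellandrene, (5R)-2-methyl-5-(propan-2-yl)cyclohexa-1,3-diene | CC1=CC[C@H](C(C)C)C=C1 | starting material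
2 | methoxyacetyl chloride | COCC(Cl)=O | starting material
3 | methoxyketene | COC=C=O | intermediate (not isolated)
4 | cis-fused 8-methoxy-2-methyl-5-(propan-2-yl)bicyclo[4.2.0]oct-2-en-7-one (endo-OMe, ring anti to i-Pr) | CC1=CC[C@H](C(C)C)[C@@H]2[C@H]1[C@H](OC)C2=O | intermediate
5 | cis-fused 3-methoxy-4-methyl-7-(propan-2-yl)-3a,6,7,7a-tetrahydro-2-benzofuran-1(3H)-one | CC1=CC[C@H](C(C)C)[C@@H]2[C@H]1[C@H](OC)OC2=O | intermediate (not isolated)
6 | cis-fused 3-hydroxy-4-methyl-7-(propan-2-yl)-3a,6,7,7a-tetrahydro-2-benzofuran-1(3H)-one | CC1=CC[C@H](C(C)C)[C@@H]2[C@H]1C(O)OC2=O | intermediate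
7 | 3,4-dihydroxy-4-methyl-7-(propan-2-yl)hexahydro-2-benzofuran-1(3H)-one (11R hydroxyl) | C[C@@]1(O)CC[C@H](C(C)C)[C@@H]2[C@H]1C(O)OC2=O | intermediate
8 | (2-bromoallyl)trimethylsilane | C=C(Br)C[Si](C)(C)C | starting material
9 | 1-ethoxycyclopropan-1-ol | CCOC1(O)CC1 | starting material
10 | [3-(trimethylsilyl)prop-1-en-2-yl]magnesium bromide | C=C([Mg]Br)C[Si](C)(C)C | intermediate (not isolated)
11 | cyclopropanone | O=C1CC1 | intermediate (not isolated)
12 | bromomagnesium 1-[3-(trimethylsilyl)prop-1-en-2-yl]cyclopropan-1-olate | C=C(C[Si](C)(C)C)C1(O[Mg]Br)CC1 | intermediate (not isolated)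
13 | 1-[3-(trimethylsilyl)prop-1-en-2-yl]cyclopropyl acetate | CC(=O)OC1(CC1)C(=C)C[Si](C)(C)C | intermediate
14 | (9R)-lactone 3-{2-[1-(acetyloxy)cyclopropyl]prop-2-en-1-yl}-4-hydroxy-4-methyl-7-(propan-2-yl)hexahydro-2-benzofuran-1(3H)-one | C[C@@]1(O)CC[C@H](C(C)C)[C@@H]2[C@H]1[C@@H](CC(=C)C3(OC(C)=O)CC3)OC2=O | intermediate
15 | lactol 3-[2-(1-hydroxycyclopropyl)prop-2-en-1-yl]-4-methyl-7-(propan-2-yl)octahydro-2-benzofuran-1,4-diol | C[C@@]1(O)CC[C@H](C(C)C)[C@@H]2[C@H]1[C@@H](CC(=C)C3(O)CC3)OC2O | intermediate
16 | open-chain hydroxy aldehyde tautomer of 15 (C2 aldehyde on C1, free C9 hydroxyl) | C[C@@]1(O)CC[C@H](C(C)C)[C@@H](C=O)[C@H]1[C@H](O)CC(=C)C2(O)CC2 | intermediate (not isolated)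
17 | (Z)-iodoalkene triol (C1: (Z)-CH=C(I)CH3; C10: (9R)-CH(OH)CH2C(=CH2)-(1-hydroxycyclopropyl); 11-OH) | C[C@@]1(O)CC[C@H](C(C)C)[C@@H](/C=C(/C)I)[C@H]1[C@H](O)CC(=C)C2(O)CC2 | intermediate
18 | (1S,2Z,9R,10S,11R,14R)-9,11-dihydroxyeunicella-2,7(19)-dien-6-one | C[C@@]1(O)CC[C@H](C(C)C)[C@H]2/C=C(/C)CCC(=O)C(=C)C[C@@H](O)[C@@H]12 | intermediate
19 | (1S,2Z,6R,9R,10S,11R,14R)-eunicella-2,7(19)-diene-6,9,11-triol | C[C@@]1(O)CC[C@H](C(C)C)[C@H]2/C=C(/C)CC[C@@H](O)C(=C)C[C@@H](O)[C@@H]12 | intermediate
20 | (1S,2Z,6R,9R,10S,11R,14R)-eunicella-2,7(19)-diene-6,9,11-triol 6,9-diacetate (CNP0303839.1) | C=C1C[C@@H](OC(C)=O)[C@@H]2[C@H](/C=C(/C)CC[C@H]1OC(C)=O)[C@@H](C(C)C)CC[C@@]2(C)O | target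

**Totals**
Total steps: 10.
Longest linear sequence: 9 steps (1, 2, 3, 5, 6, 7, 8, 9, 10, from compound 1).

**Steps most likely to fail**

Step 8 (ring closure). The palladium homoenolate may undergo β-hydride elimination to a dienone, the alkenylpalladium may engage the C7 methylene in a Heck-type path, or the C9 carbinol may be oxidised. Fallback, setting out from 17 and coming back at 18: silylate all three hydroxyls with N-(trimethylsilyl)imidazole to the tris(trimethylsilyl) ether F1. Open its siloxycyclopropane with ZnCl2 (Et2O, 23 °C) to the chlorozinc ketone homoenolate F2. Couple this with the alkenyl iodide in the same molecule under Pd(PPh3)4 (THF/DMA, 60 °C, 2 mM), a stoichiometric zinc-homoenolate Negishi closure in place of the catalytic alkoxide route, to give the bis(trimethylsilyl) ether of the macrocyclic enone F3. K2CO3 in MeOH then frees 18.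

Step 5 (C8–C9 union). The β-silyl cation formed next to the cyclopropane may ring-expand, or the lactol may ionise too slowly for the acetate-bearing allylsilane to survive. Fallback, setting out from 7 and 13 and coming back at 14: convert 13 with NBS (CH2Cl2, −78 °C) into the allylic bromide 1-(3-bromoprop-1-en-2-yl)cyclopropyl acetate F4. Add it to the aldehyde tautomer of 7 in a neutral Barbier allylation with In powder in THF/H2O (Felkin–Anh addition, same sense at C9). The resulting homoallylic hydroxy acid F5 closes to 14 on acidification.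

Step 7 (Z-iodoalkene). The thermally labile α-iodo ylide may decompose before the lactol opens, or give poor Z/E. Fallback, setting out from 15 and coming back at 18: Ramirez olefination with the ylide from [Ph3PCHBr2]Br and KOt-Bu (THF, 0 °C) gives the 1,1-dibromoalkene F6. Trans-selective Negishi methylation (MeZnCl, Pd(t-Bu3P)2, THF, 0 °C) replaces the bromine trans to C1 and gives the (Z)-bromoalkene F7. F7 is cyclised under the conditions of step 8 to 18.

**Further compounds**
F1 | step 8 | tris(trimethylsilyl) ether of 17 | C[C@@]1(O[Si](C)(C)C)CC[C@H](C(C)C)[C@@H](/C=C(/C)I)[C@H]1[C@H](O[Si](C)(C)C)CC(=C)C2(O[Si](C)(C)C)CC2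
F2 | step 8 | chlorozinc homoenolate of the C6 ketone (ring-opened F1) | C[C@@]1(O[Si](C)(C)C)CC[C@H](C(C)C)[C@@H](/C=C(/C)I)[C@H]1[C@H](O[Si](C)(C)C)CC(=C)C(=O)CC[Zn]Cl
F3 | step 8 | 9,11-bis(trimethylsilyl) ether of 18 | C[C@@]1(O[Si](C)(C)C)CC[C@H](C(C)C)[C@H]2/C=C(/C)CCC(=O)C(=C)C[C@@H](O[Si](C)(C)C)[C@@H]12
F4 | step 5 | 1-(3-bromoprop-1-en-2-yl)cyclopropyl acetate | CC(=O)OC1(CC1)C(=C)CBr
F5 | step 5 | homoallylic hydroxy acid (open form of 14) | C[C@@]1(O)CC[C@H](C(C)C)[C@@H](C(O)=O)[C@H]1[C@H](O)CC(=C)C2(OC(C)=O)CC2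
F6 | step 7 | 1,1-dibromoalkene triol | C[C@@]1(O)CC[C@H](C(C)C)[C@@H](C=C(Br)Br)[C@H]1[C@H](O)CC(=C)C2(O)CC2
F7 | step 7 | (Z)-bromoalkene triol (bromo analogue of 17) | C[C@@]1(O)CC[C@H](C(C)C)[C@@H](/C=C(/C)Br)[C@H]1[C@H](O)CC(=C)C2(O)CC2
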